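At early times the north flask, the flask asked about, shows D at 29.5% after 1.50 h, but by 12.0 h the readings have come down to a flat line.

| flask | E | X | temperature | remark | time |
|---|---|---|---|---|---|
| north | 0.015 M | 0.045 M | −20 °C | the very flask that is asked about, followed so far |  |
| south-west | 0.030 M | 0.045 M | −14 °C | run made earlier |  |
| flask | 0.015 M | 0.0450 M | −20 °C |  | 30 h |

north run (percent of the E charged)

| time / h | D / % |
|---|---|
| 1.50 | 29.5 |
| 5.00 | 12.5 |
| 8.00 | 10.0 |
| 12.0 | 8.5 |
| 20.0 | 8.2 |
| 25.0 | 8.5 |

south-west run (percent of the E charged)

| time / min | D / % |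
|---|---|
| 15.0 | 11.1 |
| 30.0 | 15.2 |
| 50.0 | 14.8 |
| 60.0 | 14.2 |
| 80.0 | 13.1 |
| 90.0 | 11.9 |

(standard deviation of a reading: 0.5 percentage points)

- dusk: at 30 h add X, 100% of the amount charged, then wait 30 h
- spring: at 30 h raise the temperature by 15 K, then wait 30 h
- summer: at 30 h take out 90% of the D then present, then wait 30 h
- winter: change nothing and wait 30 h more

- removed D is counted in
- what may be going on: Z + X <-> G + D; D <-> Q; E + X <-> G + Z; G -> L
- additions bring no volume worth counting

- D, in percent of the E first charged, at 30 h
- which option adds most D ("none" when 2 percentage points or less is all one gets) (dusk / spring / summer / winter / none)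
- D present, with what was taken out counted in, in percent of the E first charged, after dusk
- D present, with what was taken out counted in, in percent of the E first charged, after winter

The proposed steps take E through Z to D, and each takes up one X, so I count 2 X for every E that reaches D or Q. With X held at 0.0450 M, that gives a crossing charge, the [E] at which X is exactly used up, 0.0225 M: below it I expect E to be the limiting reagent, above it X.

The north flask holds less E than that, so I expect 33.3% of its X to stay free. The south-west run holds more, so I expect X to fall short there, but its readings are still falling at the end and give no plateau.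

So I read the north line as D's share of a pool of D and Q. Its last readings average 8.40%, and the line is reached earlier than the asked time, so that is my figure for now and for winter. Dusk adds X where it is in excess, so I expect nothing from it. If the pool returns to the same share of D after summer, I reckon a gain of 6.9 percentage points. Spring I can't put a figure on.

The forecast gives 8.4% for the asked time, 9% after dusk and 8.4% after winter, and it names summer; on spring it says “Warming has an unknown effect on the equilibrium”.

The flask gives 9.09%, and spring adds most, 12 points against 7.4 points for summer.

    Z + X ⇌ G + D (K = 0.260, k = 1.00 M⁻¹ min⁻¹, Ea = 39.0 kJ mol⁻¹, ΔH = −47.0 kJ mol⁻¹)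
    D ⇌ Q (K = 10.0, k = 0.0180 min⁻¹, Ea = 70.0 kJ mol⁻¹, ΔH = −38.0 kJ mol⁻¹)
    E + X ⇌ G + Z (K = 0.480, k = 2.50 M⁻¹ min⁻¹, Ea = 44.0 kJ mol⁻¹, ΔH = −7.00 kJ mol⁻¹)
    G → L (k = 0.0660 min⁻¹, Ea = 77.0 kJ mol⁻¹)
    (constants at −20 °C)

At 30.0 h the flask, charged below the crossing, has 33.3% of its X free and 0% of its E, and dusk adds 0 points. A neighbour charged with 0.037 M of E stands above the crossing of 0.0225 M: at 30.0 h it holds X at 0% of its own charge, with E at 22.9% and D at 4.05% of the E charged.

(All runs come from a simulation with made-up constants.)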